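All runs were generated by integration with made-up constants, and the scatter is random.

Two questions are asked about the flasks larch, elm and birch, and the reckoning for both rests on one quantity.

in all of them: substrate 0.10 M
- eta: reagent 0.017 M; run made earlier
- delta: reagent 0.077 M; run made earlier
- larch: reagent 0.0150 M; time 25 min
- elm: reagent 0.0300 M; time 25 min
- birch: reagent 0.0600 M; time 25 min

* amount of product at the end, in percent of the substrate charged for larch, elm, birch, in this order
* the shape of the row from first to last (falls all the way / rises, then falls / hardly changes / rises all the way / falls, then rises)

- the earlier runs were read with a standard deviation of 0.5 percentage points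
- "hardly changes" means that all values lie within two and a half points (for a concentration: within two and a half percent of the largest)

| run | time / min | product / % | substrate / % |
|---|---|---|---|
| eta | 2.50 | 10.0 | 79.0 |
| eta | 5.00 | 9.8 | 71.7 |
| eta | 8.00 | 10.0 | 62.7 |
| eta | 10.0 | 9.3 | 56.6 |
| eta | 12.0 | 9.7 | 52.7 |
| delta | 2.50 | 40.8 | 52.5 |
| delta | 5.00 | 39.2 | 47.9 |
| delta | 8.00 | 38.0 | 43.1 |
| delta | 10.0 | 36.4 | 40.5 |
| delta | 12.0 | 35.8 | 38.5 |

(each reading ± 0.5 percentage points)

In the delta run the product reads 40.8% at 2.50 min and then sinks to 35.8% at 12.0 min, while the substrate falls from 52.5% to 38.5%. A product that follows its substrate downward suggests a reversible step, substrate + reagent ⇌ product, fast enough to keep up, which is called a fast pre-equilibrium. When the forward and back rates of such a step are equal, the ratio K = [product]/([S][R]) stays constant, where [S] is the substrate concentration and [R] the free reagent, taken as the charge minus the product. The delta readings give 21.5 M⁻¹ at 2.50 min and 22.6 M⁻¹ at 12.0 min, and the last eta reading gives 25.2 M⁻¹. You take the mean of the last delta value and the eta value, the equilibrium constant K = 23.9 M⁻¹, as a reading with their scatter.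

K turns a substrate concentration into a share of the reagent held as product, f = K[S]/(1 + K[S]), so you still need the substrate at 25 min. Taking its fall as exponential, you read a rate constant of 0.0426 min⁻¹ from the eta run and a smaller one of 0.0326 min⁻¹ from the delta run. Carried on to 25 min as an estimate, these give 30.3% substrate for eta and 25.2% for delta. A straight line in the reagent charge through these two estimates gives 30.5% for larch, whose charge lies just below that of eta, 29.2% for elm and 26.6% for birch. From larch to birch f falls from 0.421 to 0.389, while the charge grows by a factor of 4.00. Your product is then 6.32% for larch, 12.3% for elm and 23.3% for birch, rising at each step .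

The forecast, made by someone who saw these runs, reads 8.2%, 15% and 25.5%, rises all the way, with the words “Loss grows with loading, but not enough to reverse the trend”, and it stands above your reckoning at each flask .

The flasks give 6.08%, 11.9% and 22.7%, and the row rises all the way.

    intermediate A ⇌ intermediate B (K = 0.580, k = 7.55 × 10⁻⁵ s⁻¹)
    substrate → intermediate A (k = 7.65 × 10⁻⁴ s⁻¹)
    substrate + reagent ⇌ product (K = 21.5 M⁻¹, k = 0.317 M⁻¹ s⁻¹)

In larch at 25.0 min, intermediate A stands at 59.3% beside 30.8% of substrate. Now use K on birch, whose substrate at the end is 27.6%: f comes to 0.398, which means 23.9% of product. The birch flask holds 22.7% of product, with 62.2% of its reagent free.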